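Ring A of nigrasin I bears oxygen on C5, C7 and C8a, and the quaternary carbon of the 1,1-dimethylallyl group sits on C8 between C7 and C8a. That pattern is cut back to a vinylketene and an alkynyl silyl ether. One thermal benzannulation of 3-ethoxycyclobutenone with a triisopropylsilyloxyalkyne already carrying the 1,1-dimethylallyl group builds ring A (bonds C8–C8a, C6–C7, C4a–C8a) and delivers three differentiated oxygens: a free phenol (later O1), a silyl ether (O7) and an ethyl ether (O5). Only C4a remains open, so formylation and a rhodium-catalysed alkyne annulation add the pyranone, ring B and the 3-prenyl group; chelation-assisted de-ethylation and fluoride finish.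

Key step: step 2

Remark: the target has no stereocentre; paraformaldehyde is entered in the compound list as its monomer, and the one stereocentre met on the way (in a transient cyclobutenone) forms racemic and is destroyed in the same flask.

Step 1
Reactants: 1 methyl 2,2-dimethylbut-3-enoate; 2 dibromomethane; 3 triisopropylsilyl trifluoromethanesulfonate (TIPSOTf)
Product: 7 triisopropyl[(3,3-dimethylpent-4-en-1-yn-1-yl)oxy]silane, via dibromomethyllithium 4 (not isolated), via lithium dibromoenolate 5 (not isolated), via lithium ynolate 6 (not isolated)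
Conditions: CH2Br2, LiTMP (lithium 2,2,6,6-tetramethylpiperidide, from the amine and n-BuLi), THF, −78 °C; then n-BuLi, −78 °C → rt; then TIPSOTf, −78 → 0 °C; short-path distillation
Reagents that add atoms: dibromomethane, BrCBr; triisopropylsilyl trifluoromethanesulfonate, CC(C)[Si](OS(=O)(=O)C(F)(F)F)(C(C)C)C(C)C
Why: Kowalski ynolate synthesis, in which dibromomethyllithium adds to the ester, the resulting dibromoketone enolate undergoes bromine–lithium exchange and a 1,2-shift of the tertiary alkyl group to the lithium ynolate, and the bulky silyl triflate then silylates the ynolate on oxygen to give a stable triisopropylsilyl ynol ether.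

Step 2
Reactants: 7 triisopropyl[(3,3-dimethylpent-4-en-1-yn-1-yl)oxy]silane; 8 3-ethoxycyclobut-2-en-1-one
Product: 13 5-ethoxy-2-(2-methylbut-3-en-2-yl)-3-[(triisopropylsilyl)oxy]phenol, via ethoxyvinylketene 9 (not isolated), via vinylcyclobutenone 10 (not isolated), via dienylketene 11 (not isolated), via cyclohexadienone 12 (not isolated)
Conditions: toluene (degassed), slow addition of 8 to 7 (1.3 equiv) at 80 °C, then 110 °C, sealed vessel
Reagents that add atoms: none
Why: Danheiser benzannulation, a reaction known for cyclobutenones and trialkylsilyloxyalkynes and applied here to a 3-alkoxycyclobutenone and an alkyne with a quaternary propargylic carbon: four-electron electrocyclic opening of 8 gives vinylketene 9, a (2+2) cycloaddition of its ketene C=C bond with the ynol ether gives cyclobutenone 10, and a second four-electron opening gives dienylketene 11. Ring A closes by thermal six-electron disrotatory electrocyclisation of 11 between the ketene carbon and the terminal methylene carbon (the C8a–C4a bond), and dienone 12 tautomerises to phenol 13. No stereocentre is retained, since the one in 10 is lost on ring opening and 13 is achiral. The single selectivity needed is the regiochemistry of the ketene–alkyne cycloaddition, and the polarisation of the silyloxyalkyne secures it: the nucleophilic carbon remote from oxygen, which carries the quaternary group, bonds to the electrophilic ketene carbon, so the 1,1-dimethylallyl carbon ends between the new phenol and the silyl ether while the ethoxy carbon lies meta to both. Slow addition of 8 keeps the ketene concentration low, which should suppress its dimerisation and the acylation of the hindered phenol.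

Step 3
Reactants: 13 5-ethoxy-2-(2-methylbut-3-en-2-yl)-3-[(triisopropylsilyl)oxy]phenol; 14 paraformaldehyde (formaldehyde source)
Product: 16 6-ethoxy-2-hydroxy-3-(2-methylbut-3-en-2-yl)-4-[(triisopropylsilyl)oxy]benzaldehyde, via salicyl alcohol 15 (not isolated)
Conditions: MgCl2 (anhydrous), Et3N, (CH2O)n, MeCN, reflux; dilute citric acid work-up
Reagents that add atoms: formaldehyde (as paraformaldehyde), C=O
Why: Casnati–Skattebøl ortho-formylation, in which the phenoxide held on MgCl2 (ArOMgCl) delivers formaldehyde to the only free ortho carbon (the future C4a) and a second formaldehyde oxidises the benzylic alkoxide by Oppenauer-type hydride transfer, under conditions that the aryl silyl ether and both alkenes should tolerate.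

Step 4
Reactants: 17 2,4-dihydroxybenzaldehyde; 3 triisopropylsilyl trifluoromethanesulfonate (TIPSOTf)
Product: 18 2,4-bis[(triisopropylsilyl)oxy]benzaldehyde
Conditions: 2,6-lutidine, CH2Cl2, 0 °C → rt
Reagents that add atoms: triisopropylsilyl trifluoromethanesulfonate, CC(C)[Si](OS(=O)(=O)C(F)(F)F)(C(C)C)C(C)C
Why: Standard O-silylation of both phenols with a silyl triflate and a hindered pyridine base, chosen so that ring B carries the same fluoride-labile group as O7 and no acid is needed at the end.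

Step 5
Reactants: 18 2,4-bis[(triisopropylsilyl)oxy]benzaldehyde; 19 carbon tetrabromide
Product: 21 1-(2,2-dibromoethenyl)-2,4-bis[(triisopropylsilyl)oxy]benzene, via dibromomethylene ylide 20 (not isolated)
Conditions: PPh3, Et3N, CH2Cl2, 0 °C
Reagents that add atoms: carbon tetrabromide, BrC(Br)(Br)Br
Why: First stage of the Corey–Fuchs alkyne synthesis, a Wittig reaction of the aldehyde with the ylide formed from CBr4 and PPh3, with Et3N buffering the medium so that the aryl silyl ethers stay intact.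

Step 6
Reactants: 21 1-(2,2-dibromoethenyl)-2,4-bis[(triisopropylsilyl)oxy]benzene; 22 1-bromo-3-methylbut-2-ene (prenyl bromide)
Product: 24 1-(5-methylhex-4-en-1-yn-1-yl)-2,4-bis[(triisopropylsilyl)oxy]benzene, via lithium acetylide 23 (not isolated)
Conditions: n-BuLi (2.1 equiv), THF, −78 → 0 °C; then CuI (10 mol %), 22, −20 °C → rt
Reagents that add atoms: 1-bromo-3-methylbut-2-ene, CC(C)=CCBr
Why: Second stage of the Corey–Fuchs sequence, in which bromine–lithium exchange and Fritsch–Buttenberg–Wiechell rearrangement give lithium acetylide 23, followed by copper-catalysed allylic substitution at the primary carbon of prenyl bromide to give the skipped enyne.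

Step 7
Reactants: 16 6-ethoxy-2-hydroxy-3-(2-methylbut-3-en-2-yl)-4-[(triisopropylsilyl)oxy]benzaldehyde; 24 1-(5-methylhex-4-en-1-yn-1-yl)-2,4-bis[(triisopropylsilyl)oxy]benzene
Product: 25 2-{2,4-bis[(triisopropylsilyl)oxy]phenyl}-5-ethoxy-8-(2-methylbut-3-en-2-yl)-3-(3-methylbut-2-en-1-yl)-7-[(triisopropylsilyl)oxy]-4H-chromen-4-one
Conditions: [RhCl(cod)]2 (2.5 mol %), 1,2,3,4-tetraphenylcyclopenta-1,3-diene (10 mol %), Cu(OAc)2·H2O (2 equiv), o-xylene, 130 °C, N2
Reagents that add atoms: none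
Why: Rhodium-catalysed oxidative annulation of a salicylaldehyde with an internal alkyne (phenoxide-directed cleavage of the aldehyde C–H bond, alkyne insertion into the acyl–rhodium bond with the aryl-bearing carbon next to rhodium, C–O reductive elimination, reoxidation by Cu(OAc)2), a reaction known to turn alkyl aryl alkynes into 3-alkyl-2-arylchromones, so ring B should land on C2 and the prenyl group on C3.

Step 8
Reactants: 25 2-{2,4-bis[(triisopropylsilyl)oxy]phenyl}-5-ethoxy-8-(2-methylbut-3-en-2-yl)-3-(3-methylbut-2-en-1-yl)-7-[(triisopropylsilyl)oxy]-4H-chromen-4-one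
Product: 26 2-{2,4-bis[(triisopropylsilyl)oxy]phenyl}-5-hydroxy-8-(2-methylbut-3-en-2-yl)-3-(3-methylbut-2-en-1-yl)-7-[(triisopropylsilyl)oxy]-4H-chromen-4-one
Conditions: MgI2·OEt2 (5 equiv), THF–toluene, 70 °C; aq Na2S2O3/NH4Cl
Reagents that add atoms: none
Why: Chelation-assisted ether cleavage, in which MgI2 bound between the C4 carbonyl oxygen and O5 activates only this ether for SN2 attack of iodide at the ethyl group, a reaction type established for 5-methoxy groups of prenylated flavonoids and expected to run more slowly but along the same course with ethyl, while any silyl ether lost here is due for removal in step 9 anyway.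

Step 9
Reactants: 26 2-{2,4-bis[(triisopropylsilyl)oxy]phenyl}-5-hydroxy-8-(2-methylbut-3-en-2-yl)-3-(3-methylbut-2-en-1-yl)-7-[(triisopropylsilyl)oxy]-4H-chromen-4-one
Product: 27 nigrasin I
Conditions: TBAF (3.5 equiv), AcOH (3.5 equiv), THF, 0 °C → rt; pH 7 buffer
Reagents that add atoms: none
Why: Fluoride-mediated cleavage of the three aryl silyl ethers under acetic acid buffering, which avoids both the protic acid that could cyclise the 7-hydroxyl onto the 1,1-dimethylallyl group or the 2'-hydroxyl onto the prenyl group and the strong base that could open the pyranone.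

Compound list
1 | methyl 2,2-dimethylbut-3-enoate | C=CC(C)(C)C(=O)OC | starting material
2 | dibromomethane | BrCBr | starting material
3 | triisopropylsilyl trifluoromethanesulfonate | CC(C)[Si](OS(=O)(=O)C(F)(F)F)(C(C)C)C(C)C | starting material
4 | dibromomethyllithium | [Li]C(Br)Br | intermediate (not isolated)
5 | lithium 1,1-dibromo-3,3-dimethylpenta-1,4-dien-2-olate | [Li+].[O-]C(=C(Br)Br)C(C)(C)C=C | intermediate (not isolated)
6 | lithium 3,3-dimethylpent-4-en-1-yn-1-olate | [Li+].[O-]C#CC(C)(C)C=C | intermediate (not isolated)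
7 | triisopropyl[(3,3-dimethylpent-4-en-1-yn-1-yl)oxy]silane | C=CC(C)(C)C#CO[Si](C(C)C)(C(C)C)C(C)C | intermediate
8 | 3-ethoxycyclobut-2-en-1-one | CCOC1=CC(=O)C1 | starting material
9 | 3-ethoxybuta-1,3-dien-1-one | C=C(OCC)C=C=O | intermediate (not isolated)
10 | 4-(1-ethoxyethenyl)-2-(2-methylbut-3-en-2-yl)-3-[(triisopropylsilyl)oxy]cyclobut-2-en-1-one (racemic) | C=CC(C)(C)C1=C(O[Si](C(C)C)(C(C)C)C(C)C)C(C(=C)OCC)C1=O | intermediate (not isolated)
11 | (3E)-5-ethoxy-2-(2-methylbut-3-en-2-yl)-3-[(triisopropylsilyl)oxy]hexa-1,3,5-trien-1-one | C=CC(C)(C)C(=C=O)/C(O[Si](C(C)C)(C(C)C)C(C)C)=C\C(=C)OCC | intermediate (not isolated)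
12 | 5-ethoxy-2-(2-methylbut-3-en-2-yl)-3-[(triisopropylsilyl)oxy]cyclohexa-2,4-dien-1-one | C=CC(C)(C)C1=C(O[Si](C(C)C)(C(C)C)C(C)C)C=C(OCC)CC1=O | intermediate (not isolated)
13 | 5-ethoxy-2-(2-methylbut-3-en-2-yl)-3-[(triisopropylsilyl)oxy]phenol | C=CC(C)(C)c1c(O)cc(OCC)cc1O[Si](C(C)C)(C(C)C)C(C)C | intermediate
14 | paraformaldehyde (as formaldehyde) | C=O | starting material
15 | 3-ethoxy-2-(hydroxymethyl)-6-(2-methylbut-3-en-2-yl)-5-[(triisopropylsilyl)oxy]phenol | C=CC(C)(C)c1c(O)c(CO)c(OCC)cc1O[Si](C(C)C)(C(C)C)C(C)C | intermediate (not isolated)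
16 | 6-ethoxy-2-hydroxy-3-(2-methylbut-3-en-2-yl)-4-[(triisopropylsilyl)oxy]benzaldehyde | C=CC(C)(C)c1c(O)c(C=O)c(OCC)cc1O[Si](C(C)C)(C(C)C)C(C)C | intermediate
17 | 2,4-dihydroxybenzaldehyde | O=Cc1ccc(O)cc1O | starting material
18 | 2,4-bis[(triisopropylsilyl)oxy]benzaldehyde | O=Cc1ccc(O[Si](C(C)C)(C(C)C)C(C)C)cc1O[Si](C(C)C)(C(C)C)C(C)C | intermediate
19 | carbon tetrabromide | BrC(Br)(Br)Br | starting material
20 | (dibromomethylidene)triphenylphosphorane | BrC(Br)=P(c1ccccc1)(c1ccccc1)c1ccccc1 | intermediate (not isolated)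
21 | 1-(2,2-dibromoethenyl)-2,4-bis[(triisopropylsilyl)oxy]benzene | BrC(Br)=Cc1ccc(O[Si](C(C)C)(C(C)C)C(C)C)cc1O[Si](C(C)C)(C(C)C)C(C)C | intermediate
22 | 1-bromo-3-methylbut-2-ene (prenyl bromide) | CC(C)=CCBr | starting material
23 | lithium {2,4-bis[(triisopropylsilyl)oxy]phenyl}acetylide | [Li]C#Cc1ccc(O[Si](C(C)C)(C(C)C)C(C)C)cc1O[Si](C(C)C)(C(C)C)C(C)C | intermediate (not isolated)
24 | 1-(5-methylhex-4-en-1-yn-1-yl)-2,4-bis[(triisopropylsilyl)oxy]benzene | CC(C)=CCC#Cc1ccc(O[Si](C(C)C)(C(C)C)C(C)C)cc1O[Si](C(C)C)(C(C)C)C(C)C | intermediate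
25 | 2-{2,4-bis[(triisopropylsilyl)oxy]phenyl}-5-ethoxy-8-(2-methylbut-3-en-2-yl)-3-(3-methylbut-2-en-1-yl)-7-[(triisopropylsilyl)oxy]-4H-chromen-4-one | C=CC(C)(C)c1c(O[Si](C(C)C)(C(C)C)C(C)C)cc(OCC)c2c(=O)c(CC=C(C)C)c(-c3ccc(O[Si](C(C)C)(C(C)C)C(C)C)cc3O[Si](C(C)C)(C(C)C)C(C)C)oc12 | intermediate
26 | 2-{2,4-bis[(triisopropylsilyl)oxy]phenyl}-5-hydroxy-8-(2-methylbut-3-en-2-yl)-3-(3-methylbut-2-en-1-yl)-7-[(triisopropylsilyl)oxy]-4H-chromen-4-one | C=CC(C)(C)c1c(O[Si](C(C)C)(C(C)C)C(C)C)cc(O)c2c(=O)c(CC=C(C)C)c(-c3ccc(O[Si](C(C)C)(C(C)C)C(C)C)cc3O[Si](C(C)C)(C(C)C)C(C)C)oc12 | intermediate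
27 | nigrasin I, 2-(2,4-dihydroxyphenyl)-5,7-dihydroxy-8-(2-methylbut-3-en-2-yl)-3-(3-methylbut-2-en-1-yl)-4H-chromen-4-one | C=CC(C)(C)c1c(O)cc(O)c2c(=O)c(CC=C(C)C)c(-c3ccc(O)cc3O)oc12 | target

Total step count: 9. Longest linear sequence: 6 steps (steps 1, 2, 3, 7, 8, 9 from ester 1; the ring B branch, steps 4, 5, 6, 7, 8, 9 from aldehyde 17, is equally long).

Steps most likely to fail

Step 2. The carbon of the alkyne that must bond to the ketene carries a quaternary group, so the cycloaddition may be slow. The ethoxyvinylketene could then dimerise or acylate the product phenol, or the vinylogous ester 8 could open so sluggishly that the ynol ether decomposes first. The fallback sets out from 3 and 22 and comes back at 27; it builds ring A by an aromatic Claisen rearrangement and carries all four oxygens as silyl ethers. Purchased phloroglucinol (benzene-1,3,5-triol) would be silylated twice with 3 (2 equiv, 2,6-lutidine, CH2Cl2) to 3,5-bis[(triisopropylsilyl)oxy]phenol F1, and alkylated with 22 (K2CO3, acetone) to the prenyl ether 1-[(3-methylbut-2-en-1-yl)oxy]-3,5-bis[(triisopropylsilyl)oxy]benzene F2. Heating with Eu(fod)3 (toluene, 80 °C) should shift the prenyl group, with allylic inversion, to either of the two equivalent ortho carbons and give 2-(2-methylbut-3-en-2-yl)-3,5-bis[(triisopropylsilyl)oxy]phenol F3. Formylation as in step 3 would give 2-hydroxy-3-(2-methylbut-3-en-2-yl)-4,6-bis[(triisopropylsilyl)oxy]benzaldehyde F4, and annulation with 24 as in step 7 would give the tetrasilyl flavone 2-{2,4-bis[(triisopropylsilyl)oxy]phenyl}-8-(2-methylbut-3-en-2-yl)-3-(3-methylbut-2-en-1-yl)-5,7-bis[(triisopropylsilyl)oxy]-4H-chromen-4-one F5. TBAF/AcOH as in step 9 would then give 27 with no ether cleavage.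

Step 7. The skipped enyne may isomerise to a conjugated system under hot acetate, the ortho-substituted aryl alkyne may insert too slowly, and the acyl–rhodium intermediate may lose CO to give a benzofuran. The fallback sets out from 16 and 18 and comes back at 25; it builds the pyranone by acylation of a ketone enolate and cyclodehydration.
- The Grignard reagent 4-methylpent-3-en-1-ylmagnesium bromide F6 (from purchased 5-bromo-2-methylpent-2-ene and Mg; 2.5 equiv, THF, 0 °C) would add to 16 to give the racemic carbinol 1-{6-ethoxy-2-hydroxy-3-(2-methylbut-3-en-2-yl)-4-[(triisopropylsilyl)oxy]phenyl}-5-methylhex-4-en-1-ol F7.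
- MnO2 (CH2Cl2, rt) would oxidise the benzylic alcohol to the ketone 1-{6-ethoxy-2-hydroxy-3-(2-methylbut-3-en-2-yl)-4-[(triisopropylsilyl)oxy]phenyl}-5-methylhex-4-en-1-one F8.
- Separately, Pinnick oxidation of 18 (NaClO2, NaH2PO4, 2-methylbut-2-ene, t-BuOH/H2O) would give 2,4-bis[(triisopropylsilyl)oxy]benzoic acid F9, and (COCl)2 with catalytic DMF would give 2,4-bis[(triisopropylsilyl)oxy]benzoyl chloride F10.
- The phenoxide–enolate dianion of F8 (LiN(SiMe3)2, 3 equiv, THF, −78 °C) would be C-acylated by F10 to the Baker–Venkataraman-type 1,3-diketone 1-{2,4-bis[(triisopropylsilyl)oxy]phenyl}-3-{6-ethoxy-2-hydroxy-3-(2-methylbut-3-en-2-yl)-4-[(triisopropylsilyl)oxy]phenyl}-2-(3-methylbut-2-en-1-yl)propane-1,3-dione F11.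
- Mild cyclodehydration (AcOH, NaOAc, 60 °C) would close the pyranone to 25.

Step 8. Attack of iodide at the ethyl carbon may be too slow, and the forcing conditions then needed could lead to addition of HI to the prenyl or vinyl group, or to cyclisation onto a phenol freed by partial desilylation. The fallback sets out from 8 and comes back at 26; it replaces the ethyl spectator group on O5 by benzyl before the benzannulation. Acid-catalysed exchange of the vinylogous ester with benzyl alcohol (cat. TsOH, PhCH2OH, toluene, 40 °C, ethanol removed under reduced pressure) would give 3-(benzyloxy)cyclobut-2-en-1-one F12. Steps 2, 3 and 7 would then be run in the same way to give 5-(benzyloxy)-2-(2-methylbut-3-en-2-yl)-3-[(triisopropylsilyl)oxy]phenol F13, 6-(benzyloxy)-2-hydroxy-3-(2-methylbut-3-en-2-yl)-4-[(triisopropylsilyl)oxy]benzaldehyde F14 and 5-(benzyloxy)-2-{2,4-bis[(triisopropylsilyl)oxy]phenyl}-8-(2-methylbut-3-en-2-yl)-3-(3-methylbut-2-en-1-yl)-7-[(triisopropylsilyl)oxy]-4H-chromen-4-one F15. The benzyl ether peri to the carbonyl would be cleaved by MgBr2·OEt2 (toluene–Et2O, 60 °C) to give 26; this should be far easier than de-ethylation because bromide attacks a benzylic carbon.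

Further compounds
F1 | step 2 | 3,5-bis[(triisopropylsilyl)oxy]phenol | Oc1cc(O[Si](C(C)C)(C(C)C)C(C)C)cc(O[Si](C(C)C)(C(C)C)C(C)C)c1
F2 | step 2 | 1-[(3-methylbut-2-en-1-yl)oxy]-3,5-bis[(triisopropylsilyl)oxy]benzene | CC(C)=CCOc1cc(O[Si](C(C)C)(C(C)C)C(C)C)cc(O[Si](C(C)C)(C(C)C)C(C)C)c1
F3 | step 2 | 2-(2-methylbut-3-en-2-yl)-3,5-bis[(triisopropylsilyl)oxy]phenol | C=CC(C)(C)c1c(O)cc(O[Si](C(C)C)(C(C)C)C(C)C)cc1O[Si](C(C)C)(C(C)C)C(C)C
F4 | step 2 | 2-hydroxy-3-(2-methylbut-3-en-2-yl)-4,6-bis[(triisopropylsilyl)oxy]benzaldehyde | C=CC(C)(C)c1c(O)c(C=O)c(O[Si](C(C)C)(C(C)C)C(C)C)cc1O[Si](C(C)C)(C(C)C)C(C)C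
F5 | step 2 | 2-{2,4-bis[(triisopropylsilyl)oxy]phenyl}-8-(2-methylbut-3-en-2-yl)-3-(3-methylbut-2-en-1-yl)-5,7-bis[(triisopropylsilyl)oxy]-4H-chromen-4-one | C=CC(C)(C)c1c(O[Si](C(C)C)(C(C)C)C(C)C)cc(O[Si](C(C)C)(C(C)C)C(C)C)c2c(=O)c(CC=C(C)C)c(-c3ccc(O[Si](C(C)C)(C(C)C)C(C)C)cc3O[Si](C(C)C)(C(C)C)C(C)C)oc12
F6 | step 7 | 4-methylpent-3-en-1-ylmagnesium bromide | CC(C)=CCC[Mg]Br
F7 | step 7 | 1-{6-ethoxy-2-hydroxy-3-(2-methylbut-3-en-2-yl)-4-[(triisopropylsilyl)oxy]phenyl}-5-methylhex-4-en-1-ol (racemic) | C=CC(C)(C)c1c(O)c(C(O)CCC=C(C)C)c(OCC)cc1O[Si](C(C)C)(C(C)C)C(C)C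
F8 | step 7 | 1-{6-ethoxy-2-hydroxy-3-(2-methylbut-3-en-2-yl)-4-[(triisopropylsilyl)oxy]phenyl}-5-methylhex-4-en-1-one | C=CC(C)(C)c1c(O)c(C(=O)CCC=C(C)C)c(OCC)cc1O[Si](C(C)C)(C(C)C)C(C)C
F9 | step 7 | 2,4-bis[(triisopropylsilyl)oxy]benzoic acid | OC(=O)c1ccc(O[Si](C(C)C)(C(C)C)C(C)C)cc1O[Si](C(C)C)(C(C)C)C(C)C
F10 | step 7 | 2,4-bis[(triisopropylsilyl)oxy]benzoyl chloride | ClC(=O)c1ccc(O[Si](C(C)C)(C(C)C)C(C)C)cc1O[Si](C(C)C)(C(C)C)C(C)C
F11 | step 7 | 1-{2,4-bis[(triisopropylsilyl)oxy]phenyl}-3-{6-ethoxy-2-hydroxy-3-(2-methylbut-3-en-2-yl)-4-[(triisopropylsilyl)oxy]phenyl}-2-(3-methylbut-2-en-1-yl)propane-1,3-dione (racemic, enolisable) | C=CC(C)(C)c1c(O)c(C(=O)C(CC=C(C)C)C(=O)c2ccc(O[Si](C(C)C)(C(C)C)C(C)C)cc2O[Si](C(C)C)(C(C)C)C(C)C)c(OCC)cc1O[Si](C(C)C)(C(C)C)C(C)C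
F12 | step 8 | 3-(benzyloxy)cyclobut-2-en-1-one | O=C1C=C(OCc2ccccc2)C1
F13 | step 8 | 5-(benzyloxy)-2-(2-methylbut-3-en-2-yl)-3-[(triisopropylsilyl)oxy]phenol | C=CC(C)(C)c1c(O)cc(OCc2ccccc2)cc1O[Si](C(C)C)(C(C)C)C(C)C
F14 | step 8 | 6-(benzyloxy)-2-hydroxy-3-(2-methylbut-3-en-2-yl)-4-[(triisopropylsilyl)oxy]benzaldehyde | C=CC(C)(C)c1c(O)c(C=O)c(OCc2ccccc2)cc1O[Si](C(C)C)(C(C)C)C(C)C
F15 | step 8 | 5-(benzyloxy)-2-{2,4-bis[(triisopropylsilyl)oxy]phenyl}-8-(2-methylbut-3-en-2-yl)-3-(3-methylbut-2-en-1-yl)-7-[(triisopropylsilyl)oxy]-4H-chromen-4-one | C=CC(C)(C)c1c(O[Si](C(C)C)(C(C)C)C(C)C)cc(OCc4ccccc4)c2c(=O)c(CC=C(C)C)c(-c3ccc(O[Si](C(C)C)(C(C)C)C(C)C)cc3O[Si](C(C)C)(C(C)C)C(C)C)oc12
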